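## Structural features

The target is a single cyclohexane ring with no other ring. C1 is a quaternary gem-dimethyl carbon, C2 carries bromine, C3 is the ring end of an exocyclic trisubstituted alkene to C7, C7 carries the bromomethyl carbon C8, C4 carries chlorine, C5 is a methylene and C6 carries chlorine. The three stereocentres are all S: C2 and C4 flank the alkylidene carbon C3 and are both allylic, C2 and C6 flank C1, the C2 bromide and the C6 chloride are cis, and the C4 chloride is trans to both. The alkene is Z, with C8 on the side of C2. Three of the four halides are allylic (C2–Br, C4–Cl, C8–Br) and so are open to SN2, SN2′, ionisation and halide exchange; the C6 chloride has β-hydrogens at C5. The real difficulty is to place two different halogens at four sites without scrambling, two of them (C2 and C6) on neopentyl carbons where substitution is slow, and to tie the alkene geometry to the C2 centre. The key step uses C4 as a latent ketone: in the enone C4(=O)–C3=C2 with a vinyl group (C7=C8) on C3, C2 is the β carbon that accepts boron, and protonation of the dienolate at C8 moves the double bond to C3=C7 with C8 anti to the carbonyl group, which is the target geometry. The same carbonyl later makes C8 vinylogously acidic, makes C6 the β carbon of a second enone arm, and ends as the C4 chloride.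

## Logic of the disconnections

19 ⇒ 18. The C2–Br and C8–Br bonds are cut back to C–O bonds. The two allylic bromides are the most labile groups, so they are made last and together by one reagent. This removes both bromines and keeps bromide away from every step that uses chloride or a phosphine. The forward step must substitute the neopentyl, allylic C2 with inversion, without SN2′ at C7 and without exchange at the C4 chloride.

18 ⇒ 17. The O–acyl bond at C8 is cut. The ester masks the primary allylic alcohol while C4 is chlorinated. Its removal must be non-basic and must leave the chlorides alone.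

17 ⇒ 16. The C4–Cl bond is cut to a C4–OH of opposite configuration. An allylic chloride is best made by SN2 from the alcohol, and it is made before any bromide exists. The forward step must choose the unhindered C4 hydroxyl over the neopentyl C2 hydroxyl and must not transpose.

16 ⇒ 15. The C4–H bond is cut back to the ketone. The free C2 hydroxyl can deliver hydride to its own face, so the C2 centre sets C4 and the anti diol results. The β-chloro ketone in 15 must survive, so the medium has to be acidic.

15 ⇒ 13 (through 14). The C6–Cl and C5–H bonds are cut (HCl across the endocyclic enone arm), together with the O–Si bond. A neopentyl chloride cannot be made by substitution, but chloride can add to the sp2 carbon C6 of an enone. The forward step needs attack at C6 and not at C7, trans to the axial silyloxy group, and it must come after every base-mediated step, because any enolate of a β-chloro ketone loses chloride.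

13 ⇒ 12 ⇒ 10 (through 11). The C8–O bond is cut to C8–Br and then to C8–H. In 10 there is no α′ hydrogen, so enolisation can only go to C8, and the vinylogous position is brominated. Oxygen and not bromine is carried at C8 from here on, because a primary allylic bromide would exchange with chloride in the hydrochlorination and the deoxychlorination and would alkylate triphenylphosphine. The forward steps need γ- and not α-attack and must keep the E geometry.

10 ⇒ 8 (through 9). The C5=C6 double bond is cut back to two C–H bonds. This opens the second enone arm; the demand is kinetic enolisation toward C5 only.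

8 ⇒ 7 ⇒ 6. The O–Si bond and then the C2–O bond are cut, the latter back to C2–B with retention. A silyl ether is chosen because it is a poor leaving group next to the enone and is held axial by allylic strain.

6 ⇒ 4 + 5. The C2–B bond and the C8–H bond are cut; this is the key step. It creates the only catalyst-set stereocentre and the exocyclic alkene in one operation from an achiral enone.

4 ⇒ 2 + 3. The C3–C7 bond is cut (cross-coupling of a vinyl unit onto the α carbon of the enone). The diene 4 must be made under mild conditions and used at once.

2 ⇒ 1. The C–I bond is cut; the enone α carbon is iodinated directly.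

## Other disconnections considered

Alternative 1: The cut goes through the ring double bond C2=C3 and the side-chain double bond C7=C8 of a diene, so that the carbocycle comes from an open-chain 1,7-enyne whose anti C4/C6 dichloride was set beforehand by organocatalytic chlorination. In the forward sense the second-generation Grubbs catalyst under ethylene closes the six-membered ring in the exo mode and gives (4S,6S)-4,6-dichloro-1-ethenyl-3,3-dimethylcyclohex-1-ene A1; a 1,4-addition of bromine across the diene would then give both C–Br bonds and the exocyclic alkene.
- In its favour: both chlorides, including the neopentyl one at C6, are made in acyclic material under catalyst control; no protecting group is needed; A1 is one step from the target.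
- Against it here: a propargylic chloride has to survive the ruthenium carbene; A1 holds an allylic chloride next to a diene; and the bromine addition has no element that controls 1,4- against 1,2-addition, the Z geometry at C3=C7 or the face at C2, while its products are allylic bromides that can equilibrate.
- Comparison: on step economy Alternative 1 is clearly better. On the C6 chloride it is also better, since no hydrochlorination of a cross-conjugated dienone is needed. On mechanism the metathesis is as dependable as the borylation. On structure the chosen plan is stronger at the hardest point: C2 is set by a catalyst, C4 and C6 are derived from it one at a time, and the alkene geometry follows from an enone preference, whereas Alternative 1 leaves C2 and the alkene geometry to its last and least controllable step.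

Alternative 2: The cut is the C2–Br bond together with the C3=C7 double bond, traced back to a bicyclo[4.1.0]heptane with bromine on the bridgehead C3 and a C2–C7 bond closing the three-membered ring. On heating in a polar medium (ZnBr2 if needed) the C3–Br bond ionises while the C2–C7 bond opens in a disrotatory way, and bromide returns to the allyl cation terminus C2 to give (2Z)-2-[(2R,4S,6R)-2-bromo-6-[(tert-butyldimethylsilyl)oxy]-4-chloro-3,3-dimethylcyclohexylidene]ethyl 2,2-dimethylpropanoate A2.
- In its favour: the opening is stereospecific, so the alkene geometry is fixed by the configuration of the cyclopropane; the neopentyl C2–Br bond forms by collapse of an ion pair and not by substitution, which is better than the last step of the chosen plan; the C8 oxygen is already present.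
- Against it here: the Z alkene needs the acyloxymethyl group to rotate inward, the sterically worse mode; the ion pair must collapse at C2 and not at C7, and on one face; the fully substituted bromocyclopropane next to the gem-dimethyl carbon is long to make with all its centres defined; after A2 the C4 silyl ether must still become the chloride and the ester the bromide in a molecule that already holds an allylic bromide, which invites halide exchange.
- Comparison: on alkene geometry the two plans are equal (each rests on a dependable principle). On making the C2–Br bond Alternative 2 is better. On access to the substrate, on the order of halogen introduction and probably on step count the chosen plan is better.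

Alternative 3: The cut is the ring bond C1–C2. BF3·OEt2 ionises a tertiary alcohol next to the C6 chloride, and the β-chloro cation at C1 is captured by the free γ carbon of a 2-silyloxyfuran, closing the six-membered ring as the fused butenolide (4S,6S,7aS)-4,6-dichloro-7,7-dimethyl-5,6,7,7a-tetrahydro-1-benzofuran-2(4H)-one A3.
- In its favour: it is biomimetic; the ring and the bond to the quaternary carbon form in one step from acyclic material that already holds both chlorides; the lactone ring locks C8 cis to C2, so the Z geometry is built in, which is equal to or better than the enone preference of the chosen plan; no ketone relay or desaturation is needed, so it could be shorter.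
- Against it here: a β-chloro tertiary cation can bridge, shift or eliminate; the C4 chloride is allylic to an electron-rich furan before cyclisation, and in A3 the acidic γ-hydrogen at C2 can expel it; the C2 centre rests only on the cyclisation transition state.
- A structural point: in A3 as drawn the ring oxygen at C2 lies on the face that bromine occupies in the target, so replacing it with inversion would give the C2 epimer. The plan needs the C2-epimeric lactone or a substitution with net retention.
- Comparison: on convergence and ring construction Alternative 3 is better; on alkene geometry it is equal or better. On control of C2, on the stability of intermediates and on predictability of the mechanism the chosen plan is better.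

Key step: step 3

Assumption: the sense of induction of the copper–Josiphos catalyst on this α-vinyl, β-neopentyl enone cannot be predicted with confidence; the route is written for the ligand enantiomer that gives (3R)-6, and the mirror-image ligand would be used if the sense proves opposite.

## Route

Step 1
Reactants: 1 4,4-dimethylcyclohex-2-en-1-one
Product: 2 2-iodo-4,4-dimethylcyclohex-2-en-1-one
Conditions: I2, pyridine, CH2Cl2, 0 °C to rt
Reagents that add atoms: iodine, II
Why: Johnson α-iodination of a cyclic enone: pyridine adds to the β carbon, the enolate is iodinated and pyridine is lost (a Baylis–Hillman-type addition–elimination), which is open because the β carbon bears hydrogen.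

Step 2
Reactants: 2 2-iodo-4,4-dimethylcyclohex-2-en-1-one; 3 2-ethenyl-4,4,5,5-tetramethyl-1,3,2-dioxaborolane (vinylboronic acid pinacol ester)
Product: 4 2-ethenyl-4,4-dimethylcyclohex-2-en-1-one
Conditions: PdCl2(dppf) (3 mol %), K2CO3, THF/H2O, 45 °C
Reagents that add atoms: none
Why: Suzuki–Miyaura coupling; α-iodoenones undergo oxidative addition readily and the vinyl boronate transfers cleanly under mild aqueous base. The cross-conjugated diene 4 is used at once, its Diels–Alder dimerisation being slowed by the gem-dimethyl group beside the ring terminus of the diene.

Step 3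
Reactants: 4 2-ethenyl-4,4-dimethylcyclohex-2-en-1-one; 5 bis(pinacolato)diboron
Product: 6 (2E,3R)-2-ethylidene-4,4-dimethyl-3-(4,4,5,5-tetramethyl-1,3,2-dioxaborolan-2-yl)cyclohexan-1-one
Conditions: CuCl (5 mol %), NaOtBu (10 mol %), (R,S)-Josiphos [(R)-1-[(S)-2-(diphenylphosphino)ferrocenyl]ethyldicyclohexylphosphine] (6 mol %), MeOH (2 equiv), THF, 0 °C to rt; then DBU (10 mol %)
Reagents that add atoms: none
Why: CuCl and NaOtBu give a copper alkoxide that exchanges with 5 to the ligated copper–boryl complex, which adds syn across the enone double bond of 4 so that boron ends on the β carbon (ring C3, the future C2 of the target) and copper on the α carbon. The copper enolate is conjugated with the vinyl group; methanol protonates this dienolate and returns the copper alkoxide. Protonation at the vinyl terminus, or at the α carbon followed by alkoxide- or DBU-mediated isomerisation through the same dienolate, moves the double bond into the exocyclic conjugated position, where the E isomer (methyl away from the carbonyl oxygen and beside an axial C–B bond) should be the stable one. The closest known reaction type is the copper–bisphosphine-catalysed enantioselective conjugate borylation of cyclic enones with B2pin2 and an alcohol; no ring is closed. The one new stereocentre is controlled by enantioface selection of the chiral copper–boryl complex at the β carbon, and it cannot epimerise afterwards because its hydrogen is not conjugated with the carbonyl group. The step needs 1,4-addition to the enone in preference to borylcupration of the vinyl group, which the polarisation of the enone should secure (only the ring β carbon is an acceptor position), and it has to outrun dimerisation of 4, which the gem-dimethyl group slows.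

Step 4
Reactants: 6 (2E,3R)-2-ethylidene-4,4-dimethyl-3-(4,4,5,5-tetramethyl-1,3,2-dioxaborolan-2-yl)cyclohexan-1-one
Product: 7 (2E,3R)-2-ethylidene-3-hydroxy-4,4-dimethylcyclohexan-1-one
Conditions: NaBO3·4H2O, THF/H2O, 0 °C to rt
Reagents that add atoms: sodium perborate tetrahydrate, [Na+].[O-]OB=O
Why: Oxidation of the C–B bond by peroxoborate: the carbon migrates from boron to oxygen with retention, so the boron-bearing centre becomes the carbinol centre unchanged. The mild, weakly basic perborate is chosen over alkaline peroxide to avoid Weitz–Scheffer epoxidation of the enone.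

Step 5
Reactants: 7 (2E,3R)-2-ethylidene-3-hydroxy-4,4-dimethylcyclohexan-1-one
Product: 8 (2E,3R)-3-[(tert-butyldimethylsilyl)oxy]-2-ethylidene-4,4-dimethylcyclohexan-1-one
Conditions: TBSOTf, 2,6-lutidine, CH2Cl2, −78 to 0 °C
Reagents that add atoms: tert-butyldimethylsilyl trifluoromethanesulfonate, CC(C)(C)[Si](C)(C)OS(=O)(=O)C(F)(F)F
Why: Silylation of a hindered neopentyl alcohol with the silyl triflate. A silyl ether is used because an ester here would be a Morita–Baylis–Hillman-type leaving group open to SN2′, and because allylic strain with C8 holds the silyloxy group axial, where it later shields one face of C6.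

Step 6
Reactants: 8 (2E,3R)-3-[(tert-butyldimethylsilyl)oxy]-2-ethylidene-4,4-dimethylcyclohexan-1-one
Product: 10 (5R,6E)-5-[(tert-butyldimethylsilyl)oxy]-6-ethylidene-4,4-dimethylcyclohex-2-en-1-one, via trimethylsilyl enol ether 9 (not isolated)
Conditions: LDA, TMSCl, THF, −78 °C; then Pd(OAc)2 (1.05 equiv), MeCN, rt
Reagents that add atoms: none
Why: Saegusa–Ito oxidation: kinetic deprotonation can only occur at the one α-methylene (target C5), and the palladium enolate formed from 9 loses hydride from C6 to give the second enone arm. The silyloxy-bearing centre is not enolisable and is untouched.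

Step 7
Reactants: 10 (5R,6E)-5-[(tert-butyldimethylsilyl)oxy]-6-ethylidene-4,4-dimethylcyclohex-2-en-1-one
Product: 12 (5R,6E)-6-(2-bromoethylidene)-5-[(tert-butyldimethylsilyl)oxy]-4,4-dimethylcyclohex-2-en-1-one, via silyl trienol ether 11 (not isolated)
Conditions: TBSOTf, Et3N, CH2Cl2, 0 °C; solvent exchange; then NBS, THF, −78 °C
Reagents that add atoms: N-bromosuccinimide, O=C1CCC(=O)N1Br
Why: Soft enolisation of a dienone that has no α′ hydrogen can only remove a proton from C8, and NBS then brominates the silyl dienol ether at the unhindered vinylogous terminus and not at the fully substituted α carbon (γ-bromination of a silyl dienol ether). The s-trans rotamer of the diene, with C8 turned toward the C2–H bond, should return the E enone.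

Step 8
Reactants: 12 (5R,6E)-6-(2-bromoethylidene)-5-[(tert-butyldimethylsilyl)oxy]-4,4-dimethylcyclohex-2-en-1-one
Product: 13 (2E)-2-[(6R)-6-[(tert-butyldimethylsilyl)oxy]-5,5-dimethyl-2-oxocyclohex-3-en-1-ylidene]ethyl 2,2-dimethylpropanoate
Conditions: CsOPiv, DMF, 0 °C to rt
Reagents that add atoms: caesium pivalate, [Cs+].[O-]C(=O)C(C)(C)C
Why: SN2 displacement of a primary allylic bromide by a carboxylate. C8 is carried as an ester because a bromide there would exchange with chloride in steps 9 and 11 and would alkylate triphenylphosphine.

Step 9
Reactants: 13 (2E)-2-[(6R)-6-[(tert-butyldimethylsilyl)oxy]-5,5-dimethyl-2-oxocyclohex-3-en-1-ylidene]ethyl 2,2-dimethylpropanoate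
Product: 15 (2E)-2-[(2S,4S)-4-chloro-2-hydroxy-3,3-dimethyl-6-oxocyclohexylidene]ethyl 2,2-dimethylpropanoate, via silylated β-chloro ketone 14 (not isolated)
Conditions: HCl (4 M in dioxane, 1.5 equiv), CH2Cl2, −40 to −20 °C; volatiles removed cold; then aq. HF (48 %), MeCN, 0 °C
Reagents that add atoms: hydrogen chloride, Cl
Why: Conjugate addition of HCl to the endocyclic enone arm makes the neopentyl C–Cl bond at an sp2 carbon, and chloride should enter C6 trans to the axial silyloxy group, which shields the other face through a 1,3-diaxial relation (the cis adduct would also be the less stable one). An adduct at C7 should revert, since its enol would have to be protonated at the crowded C3, whereas the C6 adduct ketonises at the open C5. The β-chloro ketone tolerates acid but not base, so the silyl group is removed with HF.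

Step 10
Reactants: 15 (2E)-2-[(2S,4S)-4-chloro-2-hydroxy-3,3-dimethyl-6-oxocyclohexylidene]ethyl 2,2-dimethylpropanoate
Product: 16 (2Z)-2-[(2S,4S,6R)-4-chloro-2,6-dihydroxy-3,3-dimethylcyclohexylidene]ethyl 2,2-dimethylpropanoate
Conditions: Me4NBH(OAc)3, MeCN/AcOH, −30 to −20 °C
Reagents that add atoms: none
Why: Evans–Saksena hydroxyl-directed reduction: the axial C2 hydroxyl exchanges onto boron and delivers hydride to its own face of the C4 carbonyl, so the new hydroxyl is anti to the C2 hydroxyl and cis to the C6 chloride. The acidic medium keeps the β-chloro ketone intact until it is reduced.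

Step 11
Reactants: 16 (2Z)-2-[(2S,4S,6R)-4-chloro-2,6-dihydroxy-3,3-dimethylcyclohexylidene]ethyl 2,2-dimethylpropanoate
Product: 17 (2E)-2-[(2R,4S,6S)-4,6-dichloro-2-hydroxy-3,3-dimethylcyclohexylidene]ethyl 2,2-dimethylpropanoate
Conditions: PPh3 (1.1 equiv), hexachloroacetone, CH2Cl2, −20 to 0 °C
Reagents that add atoms: hexachloroacetone, ClC(Cl)(Cl)C(=O)C(Cl)(Cl)Cl
Why: Appel-type deoxychlorination with PPh3/hexachloroacetone, which converts allylic alcohols to chlorides by SN2 with inversion and little transposition; this gives the C4 chloride trans to the C6 chloride. The unhindered equatorial C4 hydroxyl is activated and displaced, while the neopentyl C2 hydroxyl reacts slowly and any alkoxyphosphonium formed there should revert to the alcohol on work-up.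

Step 12
Reactants: 17 (2E)-2-[(2R,4S,6S)-4,6-dichloro-2-hydroxy-3,3-dimethylcyclohexylidene]ethyl 2,2-dimethylpropanoate
Product: 18 (1R,3S,5S,6E)-3,5-dichloro-6-(2-hydroxyethylidene)-2,2-dimethylcyclohexan-1-ol
Conditions: DIBAL-H (3.5 equiv), CH2Cl2, −78 °C; Rochelle salt work-up
Reagents that add atoms: none
Why: Reductive cleavage of the pivalate by i-Bu2AlH; no alkoxide base is present, and alkyl and allylic chlorides are not reduced at this temperature.

Step 13
Reactants: 18 (1R,3S,5S,6E)-3,5-dichloro-6-(2-hydroxyethylidene)-2,2-dimethylcyclohexan-1-ol
Product: 19 (2S,4S,6S)-2-bromo-3-[(Z)-2-bromoethylidene]-4,6-dichloro-1,1-dimethylcyclohexane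
Conditions: CBr4 (2.6 equiv), PPh3 (2.5 equiv), CH2Cl2, 0 °C to rt
Reagents that add atoms: carbon tetrabromide, BrC(Br)(Br)Br
Why: Appel bromination of both hydroxyls: the primary allylic one reacts first, and the axial C2 alkoxyphosphonium is then displaced by bromide with inversion, an SN2 assisted by the adjacent π bond at a carbon with no β-hydrogen. This turns the catalyst-set oxygen centre into the C2 bromide cis to the C6 chloride; CBr4 is kept in excess over PPh3 so that no free phosphine is left to quaternise the allylic bromide.

## Compound list

CIP letters change along the route wherever substituent priorities change; the only centres actually inverted are C4 (step 11) and C2 (step 13).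

1 | 4,4-dimethylcyclohex-2-en-1-one | CC1(C)CCC(=O)C=C1 | starting material
2 | 2-iodo-4,4-dimethylcyclohex-2-en-1-one | CC1(C)CCC(=O)C(I)=C1 | intermediate
3 | 2-ethenyl-4,4,5,5-tetramethyl-1,3,2-dioxaborolane | C=CB1OC(C)(C)C(C)(C)O1 | starting material
4 | 2-ethenyl-4,4-dimethylcyclohex-2-en-1-one | C=CC1=CC(C)(C)CCC1=O | intermediate
5 | bis(pinacolato)diboron | CC1(C)OB(OC1(C)C)B1OC(C)(C)C(C)(C)O1 | starting material
6 | (2E,3R)-2-ethylidene-4,4-dimethyl-3-(4,4,5,5-tetramethyl-1,3,2-dioxaborolan-2-yl)cyclohexan-1-one | CC1(C)[C@@H](B2OC(C)(C)C(C)(C)O2)/C(=C\C)C(=O)CC1 | intermediate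
7 | (2E,3R)-2-ethylidene-3-hydroxy-4,4-dimethylcyclohexan-1-one | CC1(C)[C@@H](O)/C(=C\C)C(=O)CC1 | intermediate
8 | (2E,3R)-3-[(tert-butyldimethylsilyl)oxy]-2-ethylidene-4,4-dimethylcyclohexan-1-one | CC1(C)[C@@H](O[Si](C)(C)C(C)(C)C)/C(=C\C)C(=O)CC1 | intermediate
9 | tert-butyl{[(1R,6E)-6-ethylidene-2,2-dimethyl-5-[(trimethylsilyl)oxy]cyclohex-4-en-1-yl]oxy}dimethylsilane | CC1(C)[C@@H](O[Si](C)(C)C(C)(C)C)/C(=C\C)C(O[Si](C)(C)C)=CC1 | intermediate
10 | (5R,6E)-5-[(tert-butyldimethylsilyl)oxy]-6-ethylidene-4,4-dimethylcyclohex-2-en-1-one | CC1(C)[C@@H](O[Si](C)(C)C(C)(C)C)/C(=C\C)C(=O)C=C1 | intermediate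
11 | (6R)-2,6-bis[(tert-butyldimethylsilyl)oxy]-1-ethenyl-5,5-dimethylcyclohexa-1,3-diene | CC1(C)[C@@H](O[Si](C)(C)C(C)(C)C)C(C=C)=C(O[Si](C)(C)C(C)(C)C)C=C1 | intermediate
12 | (5R,6E)-6-(2-bromoethylidene)-5-[(tert-butyldimethylsilyl)oxy]-4,4-dimethylcyclohex-2-en-1-one | CC1(C)[C@@H](O[Si](C)(C)C(C)(C)C)/C(=C\CBr)C(=O)C=C1 | intermediate
13 | (2E)-2-[(6R)-6-[(tert-butyldimethylsilyl)oxy]-5,5-dimethyl-2-oxocyclohex-3-en-1-ylidene]ethyl 2,2-dimethylpropanoate | CC1(C)[C@@H](O[Si](C)(C)C(C)(C)C)/C(=C\COC(=O)C(C)(C)C)C(=O)C=C1 | intermediate
14 | (2E)-2-[(2S,4S)-2-[(tert-butyldimethylsilyl)oxy]-4-chloro-3,3-dimethyl-6-oxocyclohexylidene]ethyl 2,2-dimethylpropanoate | CC1(C)[C@@H](O[Si](C)(C)C(C)(C)C)/C(=C\COC(=O)C(C)(C)C)C(=O)C[C@@H]1Cl | intermediate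
15 | (2E)-2-[(2S,4S)-4-chloro-2-hydroxy-3,3-dimethyl-6-oxocyclohexylidene]ethyl 2,2-dimethylpropanoate | CC1(C)[C@@H](O)/C(=C\COC(=O)C(C)(C)C)C(=O)C[C@@H]1Cl | intermediate
16 | (2Z)-2-[(2S,4S,6R)-4-chloro-2,6-dihydroxy-3,3-dimethylcyclohexylidene]ethyl 2,2-dimethylpropanoate | CC1(C)[C@@H](O)/C(=C\COC(=O)C(C)(C)C)[C@H](O)C[C@@H]1Cl | intermediate
17 | (2E)-2-[(2R,4S,6S)-4,6-dichloro-2-hydroxy-3,3-dimethylcyclohexylidene]ethyl 2,2-dimethylpropanoate | CC1(C)[C@@H](O)/C(=C\COC(=O)C(C)(C)C)[C@@H](Cl)C[C@@H]1Cl | intermediate
18 | (1R,3S,5S,6E)-3,5-dichloro-6-(2-hydroxyethylidene)-2,2-dimethylcyclohexan-1-ol | CC1(C)[C@@H](O)/C(=C\CO)[C@@H](Cl)C[C@@H]1Cl | intermediate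
19 | (2S,4S,6S)-2-bromo-3-[(Z)-2-bromoethylidene]-4,6-dichloro-1,1-dimethylcyclohexane | CC1(C)[C@H](Br)/C(=C\CBr)[C@@H](Cl)C[C@@H]1Cl | target

## Step count and least certain steps

Total: 13 steps. Longest linear sequence: 13 steps, from 1 to 19; 3 and 5 are bought and enter in steps 2 and 3.

Step 3 (key step). The most likely failures are slow addition at the neopentyl β carbon, so that borylcupration of the terminal vinyl group or dimerisation of 4 takes over, and weaker enantioface selection than with unsubstituted cyclic enones. The fallback sets out from 2 and returns at 7; it creates the oxygen-bearing centre by reagent-controlled ketone reduction and hydroxyl-directed epoxidation instead of by copper catalysis. Reduction of 2 with (R)-Me-CBS oxazaborolidine and BH3·SMe2 should give the iodo allylic alcohol F1. Suzuki coupling with 3 gives the dienol F2. VO(acac)2 and t-BuOOH epoxidise the ring alkene on the face of the hydroxyl group to give the epoxy alcohol F3. Dess–Martin oxidation gives the vinyl epoxy ketone F4. SmI2 in THF/MeOH at −78 °C cleaves the C–O bond α to the carbonyl, and DBU brings the double bond into conjugation to give 7.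

Step 9. The most likely failure is attack of chloride on the exocyclic β carbon C7, followed by loss of the allylic silyloxy group from the enol or by a second addition; the s-cis exocyclic arm is the kinetically more accessible one, and only the slow protonation at C3 argues against it. The fallback sets out from 13 and returns at 14; it masks the exocyclic arm so that only C6 can accept chloride. TBSOTf and Et3N convert 13 into the bis-silyl trienol ether F5. Anhydrous HCl at −78 °C should protonate F5 at the ring carbon C3 (kinetic α-protonation of a dienol ether) to the deconjugated enone F6. Hydrochlorination of its only enone arm gives the deconjugated chloro ketone F7, and on warming in the same acidic medium the side-chain double bond returns into conjugation to give 14.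

Step 11. The most likely failure is competing activation of the C2 hydroxyl, or SN2′ and ionisation eroding the configuration at C4, because two secondary allylic alcohols are present. The fallback sets out from 14 (isolated by leaving out the HF stage of step 9) and returns at 17; it keeps C2 silylated and sets C4 by reagent control. (S)-Me-CBS oxazaborolidine with BH3·SMe2 should reduce 14 from the face of the silyloxy group to the silylated allylic alcohol F8; this has to override the substrate bias, which is why it is not the first choice. PPh3/hexachloroacetone then gives the silylated dichloride F9 with inversion, and aq. HF in MeCN gives 17.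

Step 13. The most likely failures are SN2′ attack of bromide at C7 or ionisation at the neopentyl C2 (loss of configuration or allylic transposition), and cyclodehydration of the cis-enediol to a 2,5-dihydrofuran. The fallback sets out from 18 and returns at 19; it separates the two brominations and activates C2 as a sulfonate. One equivalent of CBr4/PPh3 at −30 °C should brominate only the primary allylic alcohol to give the bromo alcohol F10. Ms2O and pyridine give the mesylate F11, and LiBr in acetone displaces it with inversion to give 19.

## Further compounds

F1 | step 3 | (1S)-2-iodo-4,4-dimethylcyclohex-2-en-1-ol | CC1(C)C=C(I)[C@@H](O)CC1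
F2 | step 3 | (1S)-2-ethenyl-4,4-dimethylcyclohex-2-en-1-ol | CC1(C)C=C(C=C)[C@@H](O)CC1
F3 | step 3 | (1S,2S,6R)-1-ethenyl-5,5-dimethyl-7-oxabicyclo[4.1.0]heptan-2-ol | CC1(C)[C@H]2O[C@@]2(C=C)[C@@H](O)CC1
F4 | step 3 | (1R,6R)-1-ethenyl-5,5-dimethyl-7-oxabicyclo[4.1.0]heptan-2-one | CC1(C)[C@H]2O[C@@]2(C=C)C(=O)CC1
F5 | step 9 | 2-[(6R)-2,6-bis[(tert-butyldimethylsilyl)oxy]-5,5-dimethylcyclohexa-1,3-dien-1-yl]ethenyl 2,2-dimethylpropanoate | CC1(C)[C@@H](O[Si](C)(C)C(C)(C)C)C(C=COC(=O)C(C)(C)C)=C(O[Si](C)(C)C(C)(C)C)C=C1
F6 | step 9 | 2-[(2S)-2-[(tert-butyldimethylsilyl)oxy]-3,3-dimethyl-6-oxocyclohex-4-en-1-yl]ethenyl 2,2-dimethylpropanoate (mixture at ring C1) | CC1(C)[C@@H](O[Si](C)(C)C(C)(C)C)C(C=COC(=O)C(C)(C)C)C(=O)C=C1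
F7 | step 9 | 2-[(2S,4S)-2-[(tert-butyldimethylsilyl)oxy]-4-chloro-3,3-dimethyl-6-oxocyclohexyl]ethenyl 2,2-dimethylpropanoate (mixture at ring C1) | CC1(C)[C@@H](O[Si](C)(C)C(C)(C)C)C(C=COC(=O)C(C)(C)C)C(=O)C[C@@H]1Cl
F8 | step 11 | (2Z)-2-[(2S,4S,6R)-2-[(tert-butyldimethylsilyl)oxy]-4-chloro-6-hydroxy-3,3-dimethylcyclohexylidene]ethyl 2,2-dimethylpropanoate | CC1(C)[C@@H](O[Si](C)(C)C(C)(C)C)/C(=C\COC(=O)C(C)(C)C)[C@H](O)C[C@@H]1Cl
F9 | step 11 | (2E)-2-[(2R,4S,6S)-2-[(tert-butyldimethylsilyl)oxy]-4,6-dichloro-3,3-dimethylcyclohexylidene]ethyl 2,2-dimethylpropanoate | CC1(C)[C@@H](O[Si](C)(C)C(C)(C)C)/C(=C\COC(=O)C(C)(C)C)[C@@H](Cl)C[C@@H]1Cl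
F10 | step 13 | (1R,3S,5S,6E)-6-(2-bromoethylidene)-3,5-dichloro-2,2-dimethylcyclohexan-1-ol | CC1(C)[C@@H](O)/C(=C\CBr)[C@@H](Cl)C[C@@H]1Cl
F11 | step 13 | (1R,3S,5S,6E)-6-(2-bromoethylidene)-3,5-dichloro-2,2-dimethylcyclohexyl methanesulfonate | CC1(C)[C@@H](OS(C)(=O)=O)/C(=C\CBr)[C@@H](Cl)C[C@@H]1Cl
A1 | alternative 1 | (4S,6S)-4,6-dichloro-1-ethenyl-3,3-dimethylcyclohex-1-ene | CC1(C)C=C(C=C)[C@@H](Cl)C[C@@H]1Cl
A2 | alternative 2 | (2Z)-2-[(2R,4S,6R)-2-bromo-6-[(tert-butyldimethylsilyl)oxy]-4-chloro-3,3-dimethylcyclohexylidene]ethyl 2,2-dimethylpropanoate | CC1(C)[C@H](Br)/C(=C\COC(=O)C(C)(C)C)[C@H](O[Si](C)(C)C(C)(C)C)C[C@@H]1Cl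
A3 | alternative 3 | (4S,6S,7aS)-4,6-dichloro-7,7-dimethyl-5,6,7,7a-tetrahydro-1-benzofuran-2(4H)-one | CC1(C)[C@@H]2OC(=O)C=C2[C@@H](Cl)C[C@@H]1Cl
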